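## The problem

Target 27 is a diterpenoid of the enantiomeric labdane series. Labdane numbering is used for positions throughout: C1–C10 are the ring carbons, C11–C16 the side chain, C17 sits on C8, C18 and C19 on C4, and C20 on C10.

- **Skeleton.** Rings A and B form a trans-fused decalin. The ring-fusion methine C5 lies between two quaternary carbons, C4 (gem-dimethyl) and C10 (angular methyl). Ring B holds a trisubstituted C7=C8 alkene, C2 carries an equatorial acetate, and C9 carries a five-carbon chain with a methyl stereocentre at C13 and a primary acetate at C15.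
- **Ring stereocentres.** C2, C5, C9 and C10 are geometrically linked: the fusion is trans, C11 is cis to C20, and the C2 oxygen is trans to C20. One of them, once set absolutely, can therefore steer the other three.
- **C13.** It is insulated from the ring by two methylene groups and must come from a building block of known configuration.
- **Hardest bond.** C5–C10 joins a carbon next to the quaternary C4 to the quaternary C10, and the product carries a 1,3-diaxial pair of methyl groups (C20 and one C4 methyl).
- **Sensitive groups.** Both acetates are lost to hydride, amide bases, organometallics and fluoride, so they belong at the end. The C7=C8 double bond can slip to C8=C9 or out of the ring under acid. C9 is allylic and becomes epimerisable whenever C11 is a carbonyl group.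
- **Enabling feature.** Ring B is a cyclohexene. With its double bond moved one position to C6=C7, the six atoms C5–C10 are the adduct of a diene C5=C6–C7=C8 and a dienophile C9=C10. The four atoms C1–C4 of ring A tie the diene end C5 to the dienophile end C10, which makes the open-chain form a 1,7,9-decatriene. An oxygen on C7 of the diene lets the alkene be placed at C7=C8 afterwards.

## Retrosynthesis

**Acetates (C2–O and C15–O acyl bonds).** Target 27 is traced to diol 26 and from there to the bis-silyl ether 25. Putting both acetates on in the last step keeps them away from every hydride, base and fluoride used earlier. One silyl ether at each oxygen allows a single deprotection. The forward steps only need to be clean.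

**C11–C12.** Ether 25 comes from alkene 24, which is cut across C11=C12 into the bicyclic aldehyde 18 and the tetrazolyl sulfone 22 (used as its carbanion 23). A cut at C9–C11 would demand alkylation at a ring carbon flanked by C10 and would put the C9 configuration at risk. A cut at C12–C13 would destroy the only remote stereocentre. The chosen cut leaves C13 inside a four-carbon fragment and C9 inside the ring system. The forward reaction must be an olefination that does not enolise 18, followed by saturation of the new disubstituted alkene without touching C7=C8.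

**Sulfone fragment.** Sulfone 22 goes back through sulfide 21 and mono-silyl ether 20 to diol 19. The C1–S bond is cut (Mitsunobu), then the O–Si bond. The stereocentre is bought, not made. The only demand is to tell the two primary hydroxyl groups of 19 apart.

**Alkene position and C11 oxidation level.** Aldehyde 18 comes from alcohol 17 and ester 16. The C7=C8 alkene of 16 is traced to enol triflate 15, to ketone 14, and to the silyl enol ether 13, in which the double bond lies at C6=C7. This shift is what uncovers the cycloaddition retron. The forward sequence must enolise 14 toward C8, not C6, and then replace the triflate by hydrogen without moving the double bond.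

**C5–C10 and C8–C9 (key cut).** Opening both bonds of 13 gives the acyclic triene 12 and removes two rings and four stereocentres at once. Cutting only one ring (a Robinson-type or cationic closure of ring A onto a preformed ring B) would leave the C5–C10 bond between hindered centres as a separate problem. The forward step must give the trans fusion and a single diene face. The E enoate, the Z silyl enol ether and the C2 silyloxy group are there to supply this.

**Diene (C5=C6 and C7 enol ether).** Triene 12 arises from enone 11 by enolisation toward C8. Enone 11 is cut at C5=C6 into aldehyde 9 and phosphonate 10. Aldehyde 9 is the cleavage product of the vinyl group in 7, through diol 8. The vinyl group is a masked aldehyde on a quaternary carbon, so it survives the earlier steps. The forward steps must give the E enone and the Z enol ether.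

**C1–C2 and the C2 stereocentre.** Silyl ether 7 comes from carbinol 6, which is cut at C1–C2 into aldehyde 2 and silyl dienolate 5. This vinylogous aldol cut sets C2 and delivers the complete E enoate C9=C10 with C20 in one step. A non-vinylogous aldol would need a later olefination of a methyl ketone with uncertain geometry. Aldehyde 2 comes from ester 1, and dienolate 5 from ester 3 via enolate 4.

## Roads not taken

**Alternative 1: pinane cyclobutane fragmentation with cationic closure of ring A.**
- Cut: the C3–C4 and C2–O bonds are opened and a C4–C7 bond is added. C4 becomes the one-carbon bridge of a pinane-type cyclobutane across C5 and C7, with a ketone at C8 and an allyl group (C1–C3) on C10.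
- Forward step: BF3·OEt2 in acetic acid opens the strained C4–C7 bond to a tertiary C4 cation and a C8 enol. The allyl terminus C3 adds to C4 and acetate traps the C2 cation, giving the 8-oxo-17-nor diacetate A1.
- Merits: the absolute configuration comes from the chiral pool. Ring A, the C2–O bond and both acetates are present after the key step. Only the conversion of the C8 ketone into the C8 methyl/C7=C8 unit remains, about two steps against twelve here.
- Weak points: C2 is the last centre formed, from a free secondary cation, so acetate can enter from either face and elimination or hydride shift compete. The substrate needs C9 and the quaternary C10 installed by successive alkylations of a hindered bicyclic ketone. The final methyl transfer must tolerate two acetates.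
- Comparison: this road is shorter after the key step and needs no asymmetric catalysis. The chosen plan sets C2 first, with a defined configuration, and uses it to direct the ring fusion.

**Alternative 2: aldehyde-initiated Prins bicyclisation.**
- Cut: C1–C2 and C9–C10. The substrate is acyclic apart from nothing: an aldehyde at C2, an isopropenyl group (C1, C10, C20) on C5, and an E C8=C9 alkene carrying the finished side chain.
- Forward step: SnCl4 activates the aldehyde, C1 attacks C2, C9 traps the C10 cation and loss of H7 gives the 2-hydroxy 15-acetate A2.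
- Merits: it is the shortest route of all. A2 is one acetylation from the target, and the alkene and side chain are already in place.
- Weak points: after the first bond forms, the C10 cation can lose a proton (a plain carbonyl-ene outcome) faster than the trisubstituted alkene captures it. The final proton can leave from C7, C17 or C9, giving alkene isomers. The C2 carbinol configuration depends on how the Lewis-acid-bound aldehyde sits in the chair. The single controlling stereocentre C5, tertiary and next to C4, must itself be made enantioselectively.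
- Comparison: in step economy this road is clearly better. The chosen plan trades length for bond formation under orbital control with no free cation, so that every ring stereocentre follows from an alkene geometry or from C2.

**Alternative 3: gold-triggered enyne bicyclisation ended by an enol silane.**
- Cut: C8–C9 and C1–C10. The substrate has a C7≡C8 alkyne, an E C9=C10 alkene and a silyl enol ether at C1=C2.
- Forward step: Ph3PAuNTf2, a cationic monovalent gold complex, activates the alkyne. C9 adds to C8, the enol silane carbon C1 captures the C10 cation, and protodeauration at C7 gives the 2-oxo 15-silyl ether A3.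
- Merits: the reaction is catalytic and mild, and it forms the quaternary C10. The C7=C8 position is fixed by the mechanism. This is better than the chosen plan, which spends three steps and one regiochemical decision on the alkene. About three steps remain after A3.
- Weak points: the enyne can close in the five-membered mode to cyclopropyl carbene products instead of the six-membered ring. The enol silane is sensitive to the acidic gold medium. C5, between C4 and two unsaturated arms, has to be made enantioselectively. The C2 ketone must later be reduced to the equatorial alcohol although small hydrides, blocked axially by the C4 and C10 methyl groups, tend to give the axial one.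
- Comparison: the end game is shorter and the alkene placement is cleaner. The chosen plan offers a precursor built from simple aldehyde chemistry and a C2 centre that is set first and then acts as the control element.

Key step: step 8

Remark 1: in step 3 the catalyst antipode is the one whose sense of induction is attack on the Si face of aldehyde 2; both antipodes are accessible from resolved 1,1'-binaphthyl-2,2'-diamine, and the sense is an assumption to be confirmed on carbinol 6.
Remark 2: the ketene acetal geometry of 5 and the carbinol centre C8 of diol 8 are left undefined; neither survives into a later compound.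
Remark 3: systematic names use naphthalene numbering for the bicyclic compounds; the discussion uses labdane numbering.

## Route

Step 1
Reactants: 1 methyl 3,3-dimethylpent-4-enoate
Product: 2 3,3-dimethylpent-4-enal
Conditions: iBu2AlH (1.05 equiv), CH2Cl2, −78 °C; MeOH, aq. Rochelle salt
Reagents that add atoms: none
Why: Partial ester reduction; at −78 °C the aluminium hemiacetal persists and gives the aldehyde only on work-up. The volatile aldehyde is carried on as a dried solution.

Step 2
Reactants: 3 methyl 3-methylbut-2-enoate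
Product: 5 tert-butyl[(1-methoxy-3-methylbuta-1,3-dien-1-yl)oxy]dimethylsilane, via lithium dienolate 4 (not isolated)
Conditions: LiN(iPr)2, THF, −78 °C; then TBSCl, DMPU, −78 °C → rt
Reagents that add atoms: tert-butyldimethylsilyl chloride, CC(C)(C)[Si](C)(C)Cl
Why: γ-Deprotonation of the senecioate and O-silylation of the extended enolate (silyl ketene acetal formation), a standard preparation of this dienolate.

Step 3
Reactants: 2 3,3-dimethylpent-4-enal; 5 tert-butyl[(1-methoxy-3-methylbuta-1,3-dien-1-yl)oxy]dimethylsilane
Product: 6 methyl (2E,5S)-5-hydroxy-3,7,7-trimethylnona-2,8-dienoate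
Conditions: SiCl4 (1.1 equiv), chiral binaphthyldiamine-derived bisphosphoramide (5 mol %, antipode for Si-face attack), iPr2NEt (10 mol %), CH2Cl2, −72 °C; aq. KF/KH2PO4
Reagents that add atoms: none
Why: Catalytic asymmetric vinylogous Mukaiyama aldol reaction; the chiral Lewis base–trichlorosilyl cation binds the aldehyde and the dienolate attacks through its γ-carbon, so the catalyst sets the 5S carbinol (C2). The open transition state should give the 2E enoate with C20 cis to the ester.

Step 4
Reactants: 6 methyl (2E,5S)-5-hydroxy-3,7,7-trimethylnona-2,8-dienoate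
Product: 7 methyl (2E,5S)-5-[(tert-butyldimethylsilyl)oxy]-3,7,7-trimethylnona-2,8-dienoate
Conditions: TBSCl, imidazole, DMF, rt
Reagents that add atoms: tert-butyldimethylsilyl chloride, CC(C)(C)[Si](C)(C)Cl
Why: Silyl ether formation at an unhindered secondary alcohol; the bulky ether is the later control element of the cycloaddition.

Step 5
Reactants: 7 methyl (2E,5S)-5-[(tert-butyldimethylsilyl)oxy]-3,7,7-trimethylnona-2,8-dienoate
Product: 9 methyl (2E,5S)-5-[(tert-butyldimethylsilyl)oxy]-3,7,7-trimethyl-8-oxooct-2-enoate, via vicinal diol 8 (not isolated)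
Conditions: OsO4 (2 mol %), NaIO4 (4 equiv), 2,6-lutidine, dioxane/H2O, rt
Reagents that add atoms: osmium tetroxide, O=[Os](=O)(=O)=O (transfers the oxygen); sodium periodate, [Na+].[O-]I(=O)(=O)=O (terminal oxygen source)
Why: Lemieux–Johnson cleavage; OsO4 should dihydroxylate the isolated monosubstituted alkene in preference to the electron-poor trisubstituted enoate, and periodate cleaves diol 8 and reoxidises osmium.

Step 6
Reactants: 9 methyl (2E,5S)-5-[(tert-butyldimethylsilyl)oxy]-3,7,7-trimethyl-8-oxooct-2-enoate; 10 diethyl (2-oxobutyl)phosphonate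
Product: 11 methyl (2E,5S,8E)-5-[(tert-butyldimethylsilyl)oxy]-3,7,7-trimethyl-10-oxododeca-2,8-dienoate
Conditions: Ba(OH)2 (activated), THF/H2O (40:1), rt
Reagents that add atoms: none
Why: Horner–Wadsworth–Emmons olefination of a non-enolisable aldehyde with a β-ketophosphonate; the stabilised anion should give the E enone under these mild conditions.

Step 7
Reactants: 11 methyl (2E,5S,8E)-5-[(tert-butyldimethylsilyl)oxy]-3,7,7-trimethyl-10-oxododeca-2,8-dienoate
Product: 12 methyl (2E,5S,8E,10Z)-5-[(tert-butyldimethylsilyl)oxy]-3,7,7-trimethyl-10-[(triethylsilyl)oxy]dodeca-2,8,10-trienoate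
Conditions: TESOTf, Et3N, CH2Cl2, −78 → 0 °C
Reagents that add atoms: triethylsilyl trifluoromethanesulfonate, CC[Si](CC)(CC)OS(=O)(=O)C(F)(F)F
Why: Soft enolisation of the ethyl ketone, the only enolisable site of the enone (C4 is quaternary). Ethyl ketones give the Z silyl enol ether under these conditions, which places the C17 methyl on the outside of the diene.

Step 8
Reactants: 12 methyl (2E,5S,8E,10Z)-5-[(tert-butyldimethylsilyl)oxy]-3,7,7-trimethyl-10-[(triethylsilyl)oxy]dodeca-2,8,10-trienoate
Product: 13 methyl (1R,2S,4aR,7R,8aR)-7-[(tert-butyldimethylsilyl)oxy]-2,5,5,8a-tetramethyl-3-[(triethylsilyl)oxy]-1,2,4a,5,6,7,8,8a-octahydronaphthalene-1-carboxylate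
Conditions: PhMe (0.01 M), BHT (cat.), sealed tube, 170–180 °C
Reagents that add atoms: none
Why: Thermal intramolecular Diels–Alder reaction of a 1,7,9-decatriene, concerted but asynchronous with the C5–C10 bond to the enoate β-carbon more advanced; the closest known reaction type is the thermal cycloaddition of 2-silyloxy-diene trienoates with β,β-disubstituted enoates to angular-methyl trans-decalins. Ring B closes as the cyclohexene of the [4+2] addition (bonds C5–C10 and C8–C9), and ring A closes in the same event through the C1–C4 tether in the fused mode, exo at both diene and dienophile. C9 and C10 follow from suprafacial addition to the E enoate, which keeps the ester and C20 cis. The trans fusion of C5 and C10 comes from the transition state with the tether anti and the ester endo, in which C1–C4 folds like a cyclohexane chair. The absolute sense is relayed from C2, whose silyloxy group takes the equatorial site of that chair because the axial site lies between the axial C4 methyl and C20. C8 is set cis to the ester by the Z enol ether and is erased in step 10. The step needs trans over cis fusion and one diene face; the first rests on the E geometry and the endo ester, the second on the C2 stereocentre. The silyloxy group raises the diene HOMO and the gem-dimethyl group favours the reactive rotamer, which should offset the hindered trisubstituted dienophile.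

Step 9
Reactants: 13 methyl (1R,2S,4aR,7R,8aR)-7-[(tert-butyldimethylsilyl)oxy]-2,5,5,8a-tetramethyl-3-[(triethylsilyl)oxy]-1,2,4a,5,6,7,8,8a-octahydronaphthalene-1-carboxylate
Product: 14 methyl (1R,2S,4aR,7R,8aR)-7-[(tert-butyldimethylsilyl)oxy]-2,5,5,8a-tetramethyl-3-oxodecahydronaphthalene-1-carboxylate
Conditions: aq. HCl (0.5 M), THF, 0 °C
Reagents that add atoms: none
Why: Acid hydrolysis of a silyl enol ether, far faster than cleavage of the secondary alkyl silyl ether. Protonation at C6 leaves C8 as formed, and epimerisation there would be of no consequence.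

Step 10
Reactants: 14 methyl (1R,2S,4aR,7R,8aR)-7-[(tert-butyldimethylsilyl)oxy]-2,5,5,8a-tetramethyl-3-oxodecahydronaphthalene-1-carboxylate
Product: 15 methyl (1S,4aR,7R,8aR)-7-[(tert-butyldimethylsilyl)oxy]-2,5,5,8a-tetramethyl-3-{[(trifluoromethyl)sulfonyl]oxy}-1,4,4a,5,6,7,8,8a-octahydronaphthalene-1-carboxylate
Conditions: Tf2O, 2,6-di-tert-butyl-4-methylpyridine, CH2Cl2, 0 °C → rt
Reagents that add atoms: trifluoromethanesulfonic anhydride, O=S(=O)(OS(=O)(=O)C(F)(F)F)C(F)(F)F
Why: Enol triflate formation under equilibrating conditions with a hindered pyridine; loss of the C8 proton gives the tetrasubstituted, thermodynamically preferred triflate and relieves the C17/C20 1,3-diaxial strain. The C8 stereocentre disappears here.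

Step 11
Reactants: 15 methyl (1S,4aR,7R,8aR)-7-[(tert-butyldimethylsilyl)oxy]-2,5,5,8a-tetramethyl-3-{[(trifluoromethyl)sulfonyl]oxy}-1,4,4a,5,6,7,8,8a-octahydronaphthalene-1-carboxylate
Product: 16 methyl (1R,4aR,7R,8aR)-7-[(tert-butyldimethylsilyl)oxy]-2,5,5,8a-tetramethyl-1,4,4a,5,6,7,8,8a-octahydronaphthalene-1-carboxylate
Conditions: Pd(OAc)2 (5 mol %), PPh3 (10 mol %), HCO2H, Bu3N, DMF, 60 °C
Reagents that add atoms: none
Why: Palladium-catalysed formate reduction of an enol triflate (oxidative addition to zerovalent palladium, formate decarboxylation, reductive elimination). The hydrogen enters at C7 and the double bond stays at C7=C8.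

Step 12
Reactants: 16 methyl (1R,4aR,7R,8aR)-7-[(tert-butyldimethylsilyl)oxy]-2,5,5,8a-tetramethyl-1,4,4a,5,6,7,8,8a-octahydronaphthalene-1-carboxylate
Product: 17 [(1R,4aR,7R,8aR)-7-[(tert-butyldimethylsilyl)oxy]-2,5,5,8a-tetramethyl-1,4,4a,5,6,7,8,8a-octahydronaphthalen-1-yl]methanol
Conditions: iBu2AlH (2.5 equiv), CH2Cl2, −78 → 0 °C; aq. Rochelle salt
Reagents that add atoms: none
Why: Full hydride reduction of the ester to the primary alcohol; going through the alcohol is more reliable than a partial reduction of this hindered ester.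

Step 13
Reactants: 17 [(1R,4aR,7R,8aR)-7-[(tert-butyldimethylsilyl)oxy]-2,5,5,8a-tetramethyl-1,4,4a,5,6,7,8,8a-octahydronaphthalen-1-yl]methanol
Product: 18 (1R,4aR,7R,8aR)-7-[(tert-butyldimethylsilyl)oxy]-2,5,5,8a-tetramethyl-1,4,4a,5,6,7,8,8a-octahydronaphthalene-1-carbaldehyde
Conditions: Dess–Martin periodinane, NaHCO3, CH2Cl2, 0 °C → rt
Reagents that add atoms: none
Why: Dess–Martin oxidation under buffered, near-neutral conditions, chosen so that the β,γ-unsaturated aldehyde neither epimerises at C9 nor moves into conjugation. The aldehyde is used without delay.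

Step 14
Reactants: 19 (R)-2-methylbutane-1,4-diol
Product: 20 (2R)-4-[(tert-butyldiphenylsilyl)oxy]-2-methylbutan-1-ol
Conditions: TBDPSCl (1.0 equiv), imidazole, CH2Cl2, −20 °C
Reagents that add atoms: tert-butyldiphenylsilyl chloride, CC(C)(C)[Si](Cl)(c1ccccc1)c1ccccc1
Why: Silyl ether formation; the bulky chlorosilane should react preferentially at the primary hydroxyl remote from the methyl branch. The minor regioisomer and the bis-ether are separable, and the stereocentre is untouched.

Step 15
Reactants: 20 (2R)-4-[(tert-butyldiphenylsilyl)oxy]-2-methylbutan-1-ol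
Product: 21 5-{[(2R)-4-[(tert-butyldiphenylsilyl)oxy]-2-methylbutyl]sulfanyl}-1-phenyl-1H-tetrazole
Conditions: 1-phenyl-1H-tetrazole-5-thiol, PPh3, DIAD, THF, 0 °C → rt
Reagents that add atoms: 1-phenyl-1H-tetrazole-5-thiol, Sc1nnnn1-c1ccccc1
Why: Mitsunobu thioetherification of a primary alcohol; the stereocentre is one carbon away and is not involved.

Step 16
Reactants: 21 5-{[(2R)-4-[(tert-butyldiphenylsilyl)oxy]-2-methylbutyl]sulfanyl}-1-phenyl-1H-tetrazole
Product: 22 5-{[(2R)-4-[(tert-butyldiphenylsilyl)oxy]-2-methylbutyl]sulfonyl}-1-phenyl-1H-tetrazole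
Conditions: (NH4)6Mo7O24·4H2O (10 mol %), 30% aq. H2O2, EtOH, 0 °C → rt
Reagents that add atoms: hydrogen peroxide, OO
Why: Molybdate-catalysed oxidation of the sulfide to the sulfone, the usual way to tetrazolyl sulfones; the silyl ether is inert.

Step 17
Reactants: 22 5-{[(2R)-4-[(tert-butyldiphenylsilyl)oxy]-2-methylbutyl]sulfonyl}-1-phenyl-1H-tetrazole; 18 (1R,4aR,7R,8aR)-7-[(tert-butyldimethylsilyl)oxy]-2,5,5,8a-tetramethyl-1,4,4a,5,6,7,8,8a-octahydronaphthalene-1-carbaldehyde
Product: 24 tert-butyl{[(3R,4E)-5-[(1R,4aR,7R,8aR)-7-[(tert-butyldimethylsilyl)oxy]-2,5,5,8a-tetramethyl-1,4,4a,5,6,7,8,8a-octahydronaphthalen-1-yl]-3-methylpent-4-en-1-yl]oxy}diphenylsilane, via potassium sulfonyl carbanion 23 (not isolated)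
Conditions: 22, KN(SiMe3)2, THF, −78 °C; then 18, −78 °C → rt
Reagents that add atoms: none
Why: Julia–Kocienski olefination (carbanion addition, Smiles rearrangement, loss of SO2 and tetrazololate); premetalation at −78 °C keeps free base away from the aldehyde. The E isomer is expected to predominate, and the geometry is removed in step 18.

Step 18
Reactants: 24 tert-butyl{[(3R,4E)-5-[(1R,4aR,7R,8aR)-7-[(tert-butyldimethylsilyl)oxy]-2,5,5,8a-tetramethyl-1,4,4a,5,6,7,8,8a-octahydronaphthalen-1-yl]-3-methylpent-4-en-1-yl]oxy}diphenylsilane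
Product: 25 tert-butyl{[(3S)-5-[(1R,4aR,7R,8aR)-7-[(tert-butyldimethylsilyl)oxy]-2,5,5,8a-tetramethyl-1,4,4a,5,6,7,8,8a-octahydronaphthalen-1-yl]-3-methylpentyl]oxy}diphenylsilane
Conditions: 2-nitrobenzenesulfonyl hydrazide (excess, in portions), Et3N, CH2Cl2, rt
Reagents that add atoms: none
Why: Diimide reduction by concerted syn transfer of two hydrogens; the disubstituted alkene should react much faster than the hindered trisubstituted ring alkene. The C13 descriptor changes from R to S only through the priority rules.

Step 19
Reactants: 25 tert-butyl{[(3S)-5-[(1R,4aR,7R,8aR)-7-[(tert-butyldimethylsilyl)oxy]-2,5,5,8a-tetramethyl-1,4,4a,5,6,7,8,8a-octahydronaphthalen-1-yl]-3-methylpentyl]oxy}diphenylsilane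
Product: 26 (2R,4aR,8R,8aR)-8-[(3S)-5-hydroxy-3-methylpentyl]-4,4,7,8a-tetramethyl-1,2,3,4,4a,5,8,8a-octahydronaphthalen-2-ol
Conditions: Bu4NF (4 equiv), THF, rt → 50 °C
Reagents that add atoms: none
Why: Fluoride cleavage of both silyl ethers in one operation; the alkene and all stereocentres are inert to fluoride.

Step 20
Reactants: 26 (2R,4aR,8R,8aR)-8-[(3S)-5-hydroxy-3-methylpentyl]-4,4,7,8a-tetramethyl-1,2,3,4,4a,5,8,8a-octahydronaphthalen-2-ol
Product: 27 (3S)-5-[(1R,4aR,7R,8aR)-7-(acetyloxy)-2,5,5,8a-tetramethyl-1,4,4a,5,6,7,8,8a-octahydronaphthalen-1-yl]-3-methylpentyl acetate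
Conditions: Ac2O, pyridine, DMAP (cat.), CH2Cl2, rt
Reagents that add atoms: acetic anhydride, CC(=O)OC(C)=O
Why: Acyl transfer to the primary and the equatorial secondary hydroxyl under nucleophilic catalysis; non-acidic conditions leave the C7=C8 alkene in place.

## Compound list

1 | methyl 3,3-dimethylpent-4-enoate | COC(=O)CC(C)(C)C=C | starting material
2 | 3,3-dimethylpent-4-enal | O=CCC(C)(C)C=C | intermediate
3 | methyl 3-methylbut-2-enoate | COC(=O)C=C(C)C | starting material
4 | lithium 1-methoxy-3-methylbuta-1,3-dien-1-olate | [Li+].[O-]C(OC)=CC(C)=C | intermediate (not isolated)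
5 | tert-butyl[(1-methoxy-3-methylbuta-1,3-dien-1-yl)oxy]dimethylsilane (ketene acetal geometry undefined) | C=C(C)C=C(OC)O[Si](C)(C)C(C)(C)C | intermediate
6 | methyl (2E,5S)-5-hydroxy-3,7,7-trimethylnona-2,8-dienoate | COC(=O)/C=C(\C)C[C@H](O)CC(C)(C)C=C | intermediate
7 | methyl (2E,5S)-5-[(tert-butyldimethylsilyl)oxy]-3,7,7-trimethylnona-2,8-dienoate | COC(=O)/C=C(\C)C[C@H](O[Si](C)(C)C(C)(C)C)CC(C)(C)C=C | intermediate
8 | methyl (2E,5S)-5-[(tert-butyldimethylsilyl)oxy]-8,9-dihydroxy-3,7,7-trimethylnon-2-enoate (both C8 epimers) | COC(=O)/C=C(\C)C[C@H](O[Si](C)(C)C(C)(C)C)CC(C)(C)C(O)CO | intermediate (not isolated)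
9 | methyl (2E,5S)-5-[(tert-butyldimethylsilyl)oxy]-3,7,7-trimethyl-8-oxooct-2-enoate | COC(=O)/C=C(\C)C[C@H](O[Si](C)(C)C(C)(C)C)CC(C)(C)C=O | intermediate
10 | diethyl (2-oxobutyl)phosphonate | CCC(=O)CP(=O)(OCC)OCC | starting material
11 | methyl (2E,5S,8E)-5-[(tert-butyldimethylsilyl)oxy]-3,7,7-trimethyl-10-oxododeca-2,8-dienoate | COC(=O)/C=C(\C)C[C@H](O[Si](C)(C)C(C)(C)C)CC(C)(C)/C=C/C(=O)CC | intermediate
12 | methyl (2E,5S,8E,10Z)-5-[(tert-butyldimethylsilyl)oxy]-3,7,7-trimethyl-10-[(triethylsilyl)oxy]dodeca-2,8,10-trienoate | C/C=C(O[Si](CC)(CC)CC)/C=C/C(C)(C)C[C@@H](O[Si](C)(C)C(C)(C)C)C/C(C)=C/C(=O)OC | intermediate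
13 | methyl (1R,2S,4aR,7R,8aR)-7-[(tert-butyldimethylsilyl)oxy]-2,5,5,8a-tetramethyl-3-[(triethylsilyl)oxy]-1,2,4a,5,6,7,8,8a-octahydronaphthalene-1-carboxylate | COC(=O)[C@@H]1[C@H](C)C(O[Si](CC)(CC)CC)=C[C@@H]2C(C)(C)C[C@@H](O[Si](C)(C)C(C)(C)C)C[C@@]12C | intermediate
14 | methyl (1R,2S,4aR,7R,8aR)-7-[(tert-butyldimethylsilyl)oxy]-2,5,5,8a-tetramethyl-3-oxodecahydronaphthalene-1-carboxylate | COC(=O)[C@@H]1[C@H](C)C(=O)C[C@@H]2C(C)(C)C[C@@H](O[Si](C)(C)C(C)(C)C)C[C@@]12C | intermediate
15 | methyl (1S,4aR,7R,8aR)-7-[(tert-butyldimethylsilyl)oxy]-2,5,5,8a-tetramethyl-3-{[(trifluoromethyl)sulfonyl]oxy}-1,4,4a,5,6,7,8,8a-octahydronaphthalene-1-carboxylate | COC(=O)[C@@H]1C(C)=C(OS(=O)(=O)C(F)(F)F)C[C@@H]2C(C)(C)C[C@@H](O[Si](C)(C)C(C)(C)C)C[C@@]12C | intermediate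
16 | methyl (1R,4aR,7R,8aR)-7-[(tert-butyldimethylsilyl)oxy]-2,5,5,8a-tetramethyl-1,4,4a,5,6,7,8,8a-octahydronaphthalene-1-carboxylate | COC(=O)[C@@H]1C(C)=CC[C@@H]2C(C)(C)C[C@@H](O[Si](C)(C)C(C)(C)C)C[C@@]12C | intermediate
17 | [(1R,4aR,7R,8aR)-7-[(tert-butyldimethylsilyl)oxy]-2,5,5,8a-tetramethyl-1,4,4a,5,6,7,8,8a-octahydronaphthalen-1-yl]methanol | OC[C@@H]1C(C)=CC[C@@H]2C(C)(C)C[C@@H](O[Si](C)(C)C(C)(C)C)C[C@@]12C | intermediate
18 | (1R,4aR,7R,8aR)-7-[(tert-butyldimethylsilyl)oxy]-2,5,5,8a-tetramethyl-1,4,4a,5,6,7,8,8a-octahydronaphthalene-1-carbaldehyde | O=C[C@@H]1C(C)=CC[C@@H]2C(C)(C)C[C@@H](O[Si](C)(C)C(C)(C)C)C[C@@]12C | intermediate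
19 | (R)-2-methylbutane-1,4-diol | OCC[C@@H](C)CO | starting material
20 | (2R)-4-[(tert-butyldiphenylsilyl)oxy]-2-methylbutan-1-ol | CC(C)(C)[Si](c1ccccc1)(c1ccccc1)OCC[C@@H](C)CO | intermediate
21 | 5-{[(2R)-4-[(tert-butyldiphenylsilyl)oxy]-2-methylbutyl]sulfanyl}-1-phenyl-1H-tetrazole | CC(C)(C)[Si](c1ccccc1)(c1ccccc1)OCC[C@@H](C)CSc1nnnn1-c1ccccc1 | intermediate
22 | 5-{[(2R)-4-[(tert-butyldiphenylsilyl)oxy]-2-methylbutyl]sulfonyl}-1-phenyl-1H-tetrazole | CC(C)(C)[Si](c1ccccc1)(c1ccccc1)OCC[C@@H](C)CS(=O)(=O)c1nnnn1-c1ccccc1 | intermediate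
23 | potassium (2R)-4-[(tert-butyldiphenylsilyl)oxy]-2-methyl-1-[(1-phenyl-1H-tetrazol-5-yl)sulfonyl]butan-1-ide | [K+].CC(C)(C)[Si](c1ccccc1)(c1ccccc1)OCC[C@@H](C)[CH-]S(=O)(=O)c1nnnn1-c1ccccc1 | intermediate (not isolated)
24 | tert-butyl{[(3R,4E)-5-[(1R,4aR,7R,8aR)-7-[(tert-butyldimethylsilyl)oxy]-2,5,5,8a-tetramethyl-1,4,4a,5,6,7,8,8a-octahydronaphthalen-1-yl]-3-methylpent-4-en-1-yl]oxy}diphenylsilane | CC(C)(C)[Si](c1ccccc1)(c1ccccc1)OCC[C@@H](C)/C=C/[C@@H]1C(C)=CC[C@@H]2C(C)(C)C[C@@H](O[Si](C)(C)C(C)(C)C)C[C@@]12C | intermediate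
25 | tert-butyl{[(3S)-5-[(1R,4aR,7R,8aR)-7-[(tert-butyldimethylsilyl)oxy]-2,5,5,8a-tetramethyl-1,4,4a,5,6,7,8,8a-octahydronaphthalen-1-yl]-3-methylpentyl]oxy}diphenylsilane | CC(C)(C)[Si](c1ccccc1)(c1ccccc1)OCC[C@@H](C)CC[C@@H]1C(C)=CC[C@@H]2C(C)(C)C[C@@H](O[Si](C)(C)C(C)(C)C)C[C@@]12C | intermediate
26 | (2R,4aR,8R,8aR)-8-[(3S)-5-hydroxy-3-methylpentyl]-4,4,7,8a-tetramethyl-1,2,3,4,4a,5,8,8a-octahydronaphthalen-2-ol | OCC[C@@H](C)CC[C@@H]1C(C)=CC[C@@H]2C(C)(C)C[C@@H](O)C[C@@]12C | intermediate
27 | (3S)-5-[(1R,4aR,7R,8aR)-7-(acetyloxy)-2,5,5,8a-tetramethyl-1,4,4a,5,6,7,8,8a-octahydronaphthalen-1-yl]-3-methylpentyl acetate | CC(=O)OCC[C@@H](C)CC[C@@H]1C(C)=CC[C@@H]2C(C)(C)C[C@@H](OC(C)=O)C[C@@]12C | target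

## Step count and least certain steps

Total: 20 steps. Longest linear sequence: 16 steps (steps 1, 3–13, 17–20). Step 2 and steps 14–16 are side branches.

**Step 8 (key step).**
- What may go wrong: the cycloaddition may be slow, with thermal loss of the silyl dienol ether competing, and the trans-fused transition state may not win clearly over the cis-fused one. Three features work against it: the dienophile is trisubstituted; the tether makes the nucleophilic diene terminus C8 bond to the enoate α-carbon, so the silyloxy group helps less than in an intermolecular case; and the trans transition state carries the C20/axial C4 methyl interaction that the cis one avoids.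
- Fallback (from 12, returning at 14): the dienophile is activated as an aldehyde, which lowers the LUMO and has a stronger endo preference.
  - Reduction of 12 with iBu2AlH at −78 °C would give (2E,5S,8E,10Z)-5-[(tert-butyldimethylsilyl)oxy]-3,7,7-trimethyl-10-[(triethylsilyl)oxy]dodeca-2,8,10-trien-1-ol F1.
  - MnO2 in CH2Cl2 would give the corresponding trienal F2.
  - Heating F2 in toluene at a lower temperature should give the cycloadduct aldehyde (1R,2S,4aR,7R,8aR)-7-[(tert-butyldimethylsilyl)oxy]-2,5,5,8a-tetramethyl-3-[(triethylsilyl)oxy]-1,2,4a,5,6,7,8,8a-octahydronaphthalene-1-carbaldehyde F3.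
  - Dilute acid would hydrolyse the enol ether to the keto aldehyde F4.
  - Pinnick oxidation (NaClO2, NaH2PO4, 2-methylbut-2-ene) would give the keto acid F5, and Me3SiCHN2 in MeOH would give keto ester 14.

**Step 10.**
- What may go wrong: enolisation may go toward C6 instead of C8, because the C8 proton is the more hindered one and direct triflation of unsymmetrical ketones is not always fully thermodynamic. The result would be contamination by the C6=C7 triflate and, after step 11, by the wrong alkene.
- Fallback (from 14, returning at 15): the regiochemical decision is moved to a separate, equilibrating and purifiable intermediate. Me3SiCl/NaI/Et3N in MeCN would give the more substituted silyl enol ether, methyl (1S,4aR,7R,8aR)-7-[(tert-butyldimethylsilyl)oxy]-2,5,5,8a-tetramethyl-3-[(trimethylsilyl)oxy]-1,4,4a,5,6,7,8,8a-octahydronaphthalene-1-carboxylate F6. After removal of the minor isomer, PhNTf2 with CsF in DME would convert F6 into triflate 15 with the regiochemistry fixed.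

**Step 3.**
- What may go wrong: conversion may be low and enantioselectivity eroded, because enolisable aliphatic aldehydes are reversibly tied up as chlorosilyl ethers under these conditions and this one is β-branched. The sense of induction is also an assumption (Remark 1).
- Fallback (from 2, returning at 7): the C1–C2 bond is made by asymmetric propargylation and the enoate is built afterwards.
  - Allenylboronic acid pinacol ester with a chiral binaphthol-derived phosphoric acid (antipode for Si-face attack) would give (4S)-6,6-dimethyloct-7-en-1-yn-4-ol F7.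
  - TBSCl/imidazole would give tert-butyl{[(4S)-6,6-dimethyloct-7-en-1-yn-4-yl]oxy}dimethylsilane F8.
  - Zirconium-catalysed carboalumination (AlMe3, (C5H5)2ZrCl2 cat.) followed by ClCO2Me would add methyl and ester syn across the alkyne and give 7 with the E geometry fixed by the mechanism.

**Step 17 (and step 18).**
- What may go wrong: the sulfonyl carbanion may deprotonate C9 of the β,γ-unsaturated aldehyde, which would cause epimerisation or migration of the double bond into conjugation. In step 18, over-reduction of the ring alkene is possible if the hindered disubstituted alkene reacts slowly.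
- Fallback (from 18 and 20, returning at 25): the C11–C12 bond is made by carbonyl addition and no side-chain alkene is formed.
  - CBr4/PPh3 would convert 20 into {[(3R)-4-bromo-3-methylbutyl]oxy}(tert-butyl)diphenylsilane F9.
  - Mg in THF would give bromo{(2R)-4-[(tert-butyldiphenylsilyl)oxy]-2-methylbutyl}magnesium F10.
  - Addition of F10 to 18 at −78 °C would give (3R)-1-[(1R,4aR,7R,8aR)-7-[(tert-butyldimethylsilyl)oxy]-2,5,5,8a-tetramethyl-1,4,4a,5,6,7,8,8a-octahydronaphthalen-1-yl]-5-[(tert-butyldiphenylsilyl)oxy]-3-methylpentan-1-ol F11 as a mixture of C11 epimers.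
  - NaH/CS2/MeI would give the S-methyl xanthate F12, and Barton–McCombie reduction (Bu3SnH, AIBN, toluene, 80 °C) would give 25.

## Further compounds

F1 | step 8 | (2E,5S,8E,10Z)-5-[(tert-butyldimethylsilyl)oxy]-3,7,7-trimethyl-10-[(triethylsilyl)oxy]dodeca-2,8,10-trien-1-ol | C/C=C(O[Si](CC)(CC)CC)/C=C/C(C)(C)C[C@@H](O[Si](C)(C)C(C)(C)C)C/C(C)=C/CO
F2 | step 8 | (2E,5S,8E,10Z)-5-[(tert-butyldimethylsilyl)oxy]-3,7,7-trimethyl-10-[(triethylsilyl)oxy]dodeca-2,8,10-trienal | C/C=C(O[Si](CC)(CC)CC)/C=C/C(C)(C)C[C@@H](O[Si](C)(C)C(C)(C)C)C/C(C)=C/C=O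
F3 | step 8 | (1R,2S,4aR,7R,8aR)-7-[(tert-butyldimethylsilyl)oxy]-2,5,5,8a-tetramethyl-3-[(triethylsilyl)oxy]-1,2,4a,5,6,7,8,8a-octahydronaphthalene-1-carbaldehyde | O=C[C@@H]1[C@H](C)C(O[Si](CC)(CC)CC)=C[C@@H]2C(C)(C)C[C@@H](O[Si](C)(C)C(C)(C)C)C[C@@]12C
F4 | step 8 | (1R,2S,4aR,7R,8aR)-7-[(tert-butyldimethylsilyl)oxy]-2,5,5,8a-tetramethyl-3-oxodecahydronaphthalene-1-carbaldehyde | O=C[C@@H]1[C@H](C)C(=O)C[C@@H]2C(C)(C)C[C@@H](O[Si](C)(C)C(C)(C)C)C[C@@]12C
F5 | step 8 | (1R,2S,4aR,7R,8aR)-7-[(tert-butyldimethylsilyl)oxy]-2,5,5,8a-tetramethyl-3-oxodecahydronaphthalene-1-carboxylic acid | OC(=O)[C@@H]1[C@H](C)C(=O)C[C@@H]2C(C)(C)C[C@@H](O[Si](C)(C)C(C)(C)C)C[C@@]12C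
F6 | step 10 | methyl (1S,4aR,7R,8aR)-7-[(tert-butyldimethylsilyl)oxy]-2,5,5,8a-tetramethyl-3-[(trimethylsilyl)oxy]-1,4,4a,5,6,7,8,8a-octahydronaphthalene-1-carboxylate | COC(=O)[C@@H]1C(C)=C(O[Si](C)(C)C)C[C@@H]2C(C)(C)C[C@@H](O[Si](C)(C)C(C)(C)C)C[C@@]12C
F7 | step 3 | (4S)-6,6-dimethyloct-7-en-1-yn-4-ol | C#CC[C@H](O)CC(C)(C)C=C
F8 | step 3 | tert-butyl{[(4S)-6,6-dimethyloct-7-en-1-yn-4-yl]oxy}dimethylsilane | C#CC[C@H](O[Si](C)(C)C(C)(C)C)CC(C)(C)C=C
F9 | step 17 | {[(3R)-4-bromo-3-methylbutyl]oxy}(tert-butyl)diphenylsilane | CC(C)(C)[Si](c1ccccc1)(c1ccccc1)OCC[C@@H](C)CBr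
F10 | step 17 | bromo{(2R)-4-[(tert-butyldiphenylsilyl)oxy]-2-methylbutyl}magnesium | CC(C)(C)[Si](c1ccccc1)(c1ccccc1)OCC[C@@H](C)C[Mg]Br
F11 | step 17 | (3R)-1-[(1R,4aR,7R,8aR)-7-[(tert-butyldimethylsilyl)oxy]-2,5,5,8a-tetramethyl-1,4,4a,5,6,7,8,8a-octahydronaphthalen-1-yl]-5-[(tert-butyldiphenylsilyl)oxy]-3-methylpentan-1-ol (both C1 epimers) | CC(C)(C)[Si](c1ccccc1)(c1ccccc1)OCC[C@@H](C)CC(O)[C@@H]1C(C)=CC[C@@H]2C(C)(C)C[C@@H](O[Si](C)(C)C(C)(C)C)C[C@@]12C
F12 | step 17 | O-{(3R)-1-[(1R,4aR,7R,8aR)-7-[(tert-butyldimethylsilyl)oxy]-2,5,5,8a-tetramethyl-1,4,4a,5,6,7,8,8a-octahydronaphthalen-1-yl]-5-[(tert-butyldiphenylsilyl)oxy]-3-methylpentyl} S-methyl carbonodithioate (both C1 epimers) | CC(C)(C)[Si](c1ccccc1)(c1ccccc1)OCC[C@@H](C)CC(OC(=S)SC)[C@@H]1C(C)=CC[C@@H]2C(C)(C)C[C@@H](O[Si](C)(C)C(C)(C)C)C[C@@]12C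
A1 | alternative 1 | 2,15-diacetoxy-17-nor-ent-labdan-8-one | CC(=O)OCC[C@@H](C)CC[C@@H]1C(=O)CC[C@@H]2C(C)(C)C[C@@H](OC(C)=O)C[C@@]12C
A2 | alternative 2 | 2-hydroxy-ent-labd-7-en-15-yl acetate | CC(=O)OCC[C@@H](C)CC[C@@H]1C(C)=CC[C@@H]2C(C)(C)C[C@@H](O)C[C@@]12C
A3 | alternative 3 | 15-[(tert-butyldimethylsilyl)oxy]-ent-labd-7-en-2-one | CC(C)(C)[Si](C)(C)OCC[C@@H](C)CC[C@@H]1C(C)=CC[C@@H]2C(C)(C)CC(=O)C[C@@]12C
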